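**Assumption:** positions are labelled C1–C15 by germacrane numbering (C6 lactone carbinol, C7 ring-fusion carbon, C8 angelate carbon, C10 quaternary furanone carbon); tert-butyldimethyl(prop-2-yn-1-yloxy)silane and angelic acid are taken as purchased.

## Retrosynthetic overview

1. The ten-membered carbocycle is formed last, by ring-closing metathesis at C4=C5 between a furanone isopropenyl group and a C6 vinyl group; the C8 angelate comes from the 8-epi alcohol by Mitsunobu inversion.
2. Key bond C7–C8: intermolecular zinc Barbier allylation of furanone aldehyde 19 with bromomethyl butenolide 30. It sets C7 and C8 and converts the butenolide into the trans-fused α-methylene lactone.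
3. Furanone 19 (first ring): intermolecular aldol of an α-silyloxy methyl ketone with methacrolein, oxidation, cyclodehydration; C10 comes from (S)-lactic acid by Seebach allylation.
4. Butenolide 30 (second ring): acetylide addition to acrolein, lipase resolution (C6), hydroalumination–iodination, carbonylative lactonisation, bromination.
5. Ring order: furanone, then butenolide/α-methylene lactone, then the ten-membered ring.

## Route

### Furanone aldehyde (steps 1–10)

**Step 1**
Reactants: 1 (S)-lactic acid; 2 pivalaldehyde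
Product: 3 (2S,5S)-2-tert-butyl-5-methyl-1,3-dioxolan-4-one
Conditions: TsOH·H2O (cat.), H2SO4 (cat.), pentane, reflux, Dean–Stark; recrystallisation from pentane at −78 °C
Reagents that add atoms: none
Why: Acid-catalysed acetalisation (first stage of Seebach self-regeneration of stereocentres) favours the cis acetal (about 4:1), which crystallises pure, so the lactic acid centre fixes the new acetal centre as 2S.

**Step 2**
Reactants: 3 (2S,5S)-2-tert-butyl-5-methyl-1,3-dioxolan-4-one; 4 allyl bromide
Product: 6 (2S,5R)-2-tert-butyl-5-methyl-5-(prop-2-en-1-yl)-1,3-dioxolan-4-one, via lithium enolate 5 (not isolated)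
Conditions: LiN(iPr)2, THF, −78 °C; then 4, −78 → −20 °C
Reagents that add atoms: none
Why: Enolate alkylation in which the tert-butyl group blocks one face, so allyl bromide enters trans to it and the quaternary centre (future C10) is regenerated as 5R with high diastereoselectivity.

**Step 3**
Reactants: 6 (2S,5R)-2-tert-butyl-5-methyl-5-(prop-2-en-1-yl)-1,3-dioxolan-4-one
Product: 7 (2R)-2-hydroxy-N-methoxy-N,2-dimethylpent-4-enamide
Conditions: MeNH(OMe)·HCl, AlMe3, CH2Cl2, 0 °C → rt; aqueous Rochelle salt work-up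
Reagents that add atoms: N,O-dimethylhydroxylamine hydrochloride (CNOC.Cl)
Why: Weinreb aminolysis of the acetal-type lactone by the aluminium amide opens the ring and the hemiacetal collapses with loss of pivalaldehyde, leaving the quaternary centre untouched.

**Step 4**
Reactants: 7 (2R)-2-hydroxy-N-methoxy-N,2-dimethylpent-4-enamide
Product: 10 (2R)-2-hydroxy-N,4,4-trimethoxy-N,2-dimethylbutanamide, via ozonide 8 (not isolated), via hydroxy aldehyde 9 (not isolated)
Conditions: O3, CH2Cl2, −78 °C; Me2S, −78 °C → rt; then MeOH, HC(OMe)3, TsOH·H2O (cat.), rt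
Reagents that add atoms: trimethyl orthoformate (COC(OC)OC)
Why: Ozonolysis of the only alkene with reductive work-up, followed at once by acid-catalysed acetalisation, masks the retro-aldol-prone β-hydroxy aldehyde as its dimethyl acetal without touching the stereocentre.

**Step 5**
Reactants: 10 (2R)-2-hydroxy-N,4,4-trimethoxy-N,2-dimethylbutanamide
Product: 11 (2R)-N,4,4-trimethoxy-N,2-dimethyl-2-[(trimethylsilyl)oxy]butanamide
Conditions: 1-(trimethylsilyl)imidazole, CH2Cl2, rt
Reagents that add atoms: 1-(trimethylsilyl)imidazole (C[Si](C)(C)n1ccnc1)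
Why: Neutral silylation of the tertiary alcohol by a powerful silyl donor leaves the acetal intact and gives the α-silyloxy carbonyl pattern needed for the furanone aldol sequence.

**Step 6**
Reactants: 11 (2R)-N,4,4-trimethoxy-N,2-dimethyl-2-[(trimethylsilyl)oxy]butanamide
Product: 12 (3R)-5,5-dimethoxy-3-methyl-3-[(trimethylsilyl)oxy]pentan-2-one
Conditions: MeMgBr, THF, 0 °C; then pH 7 buffer
Reagents that add atoms: methylmagnesium bromide (C[Mg]Br)
Why: Grignard addition to a Weinreb amide stops at the chelated tetrahedral intermediate and releases the methyl ketone (C1, C2) only on work-up.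

**Step 7**
Reactants: 12 (3R)-5,5-dimethoxy-3-methyl-3-[(trimethylsilyl)oxy]pentan-2-one; 13 methacrolein
Product: 15 (6R)-3-hydroxy-8,8-dimethoxy-2,6-dimethyl-6-[(trimethylsilyl)oxy]oct-1-en-5-one (both C3 epimers), via lithium enolate 14 (not isolated)
Conditions: LiN(iPr)2, THF, −78 °C; then 13, −78 °C; AcOH quench at −78 °C
Reagents that add atoms: none
Why: Intermolecular aldol addition in which the only possible enolate (methyl side) adds 1,2 to methacrolein, forming C2–C3; the new carbinol centre is formed as a mixture and is erased in step 8.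

**Step 8**
Reactants: 15 (6R)-3-hydroxy-8,8-dimethoxy-2,6-dimethyl-6-[(trimethylsilyl)oxy]oct-1-en-5-one
Product: 16 (6R)-8,8-dimethoxy-2,6-dimethyl-6-[(trimethylsilyl)oxy]oct-1-ene-3,5-dione
Conditions: Dess–Martin periodinane, pyridine, CH2Cl2, 0 °C → rt
Reagents that add atoms: none
Why: Dess–Martin oxidation of the β-hydroxy ketone to the 1,3-diketone under buffered conditions that preserve the silyl ether and the acetal.

**Step 9**
Reactants: 16 (6R)-8,8-dimethoxy-2,6-dimethyl-6-[(trimethylsilyl)oxy]oct-1-ene-3,5-dione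
Product: 18 (2R)-2-(2,2-dimethoxyethyl)-2-methyl-5-(prop-1-en-2-yl)furan-3(2H)-one, via hydroxy diketone 17 (not isolated)
Conditions: TsOH·H2O (10 mol %), MeOH, 0 °C → rt
Reagents that add atoms: none
Why: Acid removes the silyl group, and the tertiary alcohol closes onto the distal ketone and dehydrates (cyclodehydration) to the 3(2H)-furanone; in methanol the acetal survives, so the diketone never meets a free aldehyde.

**Step 10**
Reactants: 18 (2R)-2-(2,2-dimethoxyethyl)-2-methyl-5-(prop-1-en-2-yl)furan-3(2H)-one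
Product: 19 [(2R)-2-methyl-3-oxo-5-(prop-1-en-2-yl)-2,3-dihydrofuran-2-yl]acetaldehyde
Conditions: TFA/H2O (1:1), CHCl3, 0 °C; used crude
Reagents that add atoms: water (O)
Why: Acetal hydrolysis under acid, to which the furanone is stable and which avoids the base-induced β-elimination of the furanone oxygen from this aldehyde.

### Bromomethyl butenolide (steps 11–17)

**Step 11**
Reactants: 20 tert-butyldimethyl(prop-2-yn-1-yloxy)silane; 21 acrolein
Product: 23 rac-6-[(tert-butyldimethylsilyl)oxy]hex-1-en-4-yn-3-ol, via lithium acetylide 22 (not isolated)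
Conditions: n-BuLi, THF, −78 °C; then 21, −78 °C; AcOH quench
Reagents that add atoms: none
Why: 1,2-Addition of a lithium acetylide to acrolein assembles C5–C7, C11 and C13 in one step as the racemic vinyl alkynyl carbinol.

**Step 12**
Reactants: 23 rac-6-[(tert-butyldimethylsilyl)oxy]hex-1-en-4-yn-3-ol
Product: 24 (3R)-6-[(tert-butyldimethylsilyl)oxy]hex-1-en-4-yn-3-yl acetate
Conditions: Amano lipase PS (immobilised), vinyl acetate, MTBE, 30 °C, stopped near 50 % conversion; chromatography
Reagents that add atoms: vinyl acetate (CC(=O)OC=C)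
Why: Lipase-catalysed kinetic resolution by transesterification acylates, by Kazlauskas' rule (small vinyl, large alkynyl), the 3R enantiomer, which sets C6; the unreacted (S)-enantiomer of 23 is separated, so the yield is at most 50 %.

**Step 13**
Reactants: 24 (3R)-6-[(tert-butyldimethylsilyl)oxy]hex-1-en-4-yn-3-yl acetate
Product: 25 (3R)-6-[(tert-butyldimethylsilyl)oxy]hex-1-en-4-yn-3-ol
Conditions: K2CO3 (cat.), MeOH, 0 °C
Reagents that add atoms: none
Why: Mild transesterification removes the acetate without touching the silyl ether or the carbinol configuration.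

**Step 14**
Reactants: 25 (3R)-6-[(tert-butyldimethylsilyl)oxy]hex-1-en-4-yn-3-ol
Product: 27 (3R,4Z)-6-[(tert-butyldimethylsilyl)oxy]-5-iodohexa-1,4-dien-3-ol, via sodium alkenylaluminate 26 (not isolated)
Conditions: NaAlH2(OCH2CH2OMe)2, THF, 0 °C; then [I][I] in THF, −78 °C
Reagents that add atoms: iodine ([I][I])
Why: Hydroxyl-directed trans-hydroalumination puts aluminium on the distal alkyne carbon in a five-membered aluminate, and iodinolysis with retention gives the Z iodide cis to the carbinol; low temperature suppresses loss of the silyloxy group to an allene.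

**Step 15**
Reactants: 27 (3R,4Z)-6-[(tert-butyldimethylsilyl)oxy]-5-iodohexa-1,4-dien-3-ol
Product: 28 (5R)-3-{[(tert-butyldimethylsilyl)oxy]methyl}-5-vinylfuran-2(5H)-one
Conditions: PdCl2(PPh3)2 (5 mol %), CO (1 atm), K2CO3, THF, rt
Reagents that add atoms: carbon monoxide ([C-]#[O+])
Why: Palladium-catalysed carbonylative lactonisation (oxidative addition, CO insertion, capture of the acylpalladium by the cis hydroxyl) closes the butenolide; solid K2CO3 at rt limits epimerisation of the acidic C6–H.

**Step 16**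
Reactants: 28 (5R)-3-{[(tert-butyldimethylsilyl)oxy]methyl}-5-vinylfuran-2(5H)-one
Product: 29 (5R)-3-(hydroxymethyl)-5-vinylfuran-2(5H)-one
Conditions: CSA (cat.), MeOH/CH2Cl2, 0 °C → rt
Reagents that add atoms: none
Why: Acid-catalysed methanolysis of the primary silyl ether avoids any base near the C6–H.

**Step 17**
Reactants: 29 (5R)-3-(hydroxymethyl)-5-vinylfuran-2(5H)-one
Product: 30 (5R)-3-(bromomethyl)-5-vinylfuran-2(5H)-one
Conditions: CBr4, PPh3, CH2Cl2, 0 °C
Reagents that add atoms: carbon tetrabromide (BrC(Br)(Br)Br)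
Why: Appel bromination of the primary allylic alcohol proceeds under neutral conditions by direct SN2 displacement.

### Fragment union and endgame (steps 18–20)

**Step 18**
Reactants: 19 [(2R)-2-methyl-3-oxo-5-(prop-1-en-2-yl)-2,3-dihydrofuran-2-yl]acetaldehyde; 30 (5R)-3-(bromomethyl)-5-vinylfuran-2(5H)-one
Product: 32 (4R,5R)-4-{(1S)-1-hydroxy-2-[(2R)-2-methyl-3-oxo-5-(prop-1-en-2-yl)-2,3-dihydrofuran-2-yl]ethyl}-3-methylidene-5-vinyloxolan-2-one, via allylzinc bromide 31 (not isolated)
Conditions: Zn dust, THF/sat. aq. NH4Cl, 0 °C → rt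
Reagents that add atoms: none
Why: Barbier-type carbonyl allylation in which the allylzinc attacks the aldehyde through C7 in a closed chair transition state on the face anti to the C6 vinyl group, giving the trans C6/C7 lactone (7R) and the 7,8-anti alcohol (8S) while the double bond moves to the exocyclic methylene.

**Step 19**
Reactants: 32 (4R,5R)-4-{(1S)-1-hydroxy-2-[(2R)-2-methyl-3-oxo-5-(prop-1-en-2-yl)-2,3-dihydrofuran-2-yl]ethyl}-3-methylidene-5-vinyloxolan-2-one; 33 angelic acid
Product: 34 (1R)-1-[(2R,3R)-4-methylidene-5-oxo-2-vinyloxolan-3-yl]-2-[(2R)-2-methyl-3-oxo-5-(prop-1-en-2-yl)-2,3-dihydrofuran-2-yl]ethyl (2Z)-2-methylbut-2-enoate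
Conditions: PPh3, DIAD, toluene, 0 °C → rt (3 equiv each of 33, PPh3, DIAD; betaine pre-formed)
Reagents that add atoms: none
Why: Mitsunobu esterification inverts C8 by SN2 (8S to 8R), and because angelic acid reacts as a carboxylate nucleophile and is never activated at its acyl carbon, the Z geometry is kept.

**Step 20**
Reactants: 34 (1R)-1-[(2R,3R)-4-methylidene-5-oxo-2-vinyloxolan-3-yl]-2-[(2R)-2-methyl-3-oxo-5-(prop-1-en-2-yl)-2,3-dihydrofuran-2-yl]ethyl (2Z)-2-methylbut-2-enoate
Product: 35 15-deoxybudlein A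
Conditions: second-generation Hoveyda–Grubbs catalyst (20 mol %, in portions), 1,4-benzoquinone (20 mol %), toluene (1 mM), 90 °C
Reagents that add atoms: none
Why: Ring-closing metathesis between the vinyl and isopropenyl groups closes the ten-membered ring, whose size forces the Z C4=C5 geometry; the angelate and the exocyclic methylene are too hindered and electron-poor to compete, and benzoquinone suppresses ruthenium hydride isomerisation.

## Compound list

1 | (S)-lactic acid | C[C@H](O)C(=O)O | starting material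
2 | pivalaldehyde | CC(C)(C)C=O | starting material
3 | (2S,5S)-2-tert-butyl-5-methyl-1,3-dioxolan-4-one | C[C@@H]1O[C@H](C(C)(C)C)OC1=O | intermediate
4 | allyl bromide | C=CCBr | starting material
5 | lithium enolate of 3 (not isolated) | CC1=C(O[Li])O[C@@H](C(C)(C)C)O1 | intermediate
6 | (2S,5R)-2-tert-butyl-5-methyl-5-(prop-2-en-1-yl)-1,3-dioxolan-4-one | C[C@]1(CC=C)O[C@H](C(C)(C)C)OC1=O | intermediate
7 | (2R)-2-hydroxy-N-methoxy-N,2-dimethylpent-4-enamide | C=CC[C@@](C)(O)C(=O)N(C)OC | intermediate
8 | (2R)-2-hydroxy-N-methoxy-N,2-dimethyl-3-(1,2,4-trioxolan-3-yl)propanamide, ozonide (not isolated) | C1OC(C[C@@](C)(O)C(=O)N(C)OC)OO1 | intermediate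
9 | (2R)-2-hydroxy-N-methoxy-N,2-dimethyl-4-oxobutanamide (not isolated) | O=CC[C@@](C)(O)C(=O)N(C)OC | intermediate
10 | (2R)-2-hydroxy-N,4,4-trimethoxy-N,2-dimethylbutanamide | COC(OC)C[C@@](C)(O)C(=O)N(C)OC | intermediate
11 | (2R)-N,4,4-trimethoxy-N,2-dimethyl-2-[(trimethylsilyl)oxy]butanamide | COC(OC)C[C@@](C)(O[Si](C)(C)C)C(=O)N(C)OC | intermediate
12 | (3R)-5,5-dimethoxy-3-methyl-3-[(trimethylsilyl)oxy]pentan-2-one | COC(OC)C[C@@](C)(O[Si](C)(C)C)C(C)=O | intermediate
13 | methacrolein | CC(=C)C=O | starting material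
14 | lithium (3R)-5,5-dimethoxy-3-methyl-3-[(trimethylsilyl)oxy]pent-1-en-2-olate (not isolated) | C=C(O[Li])[C@](C)(O[Si](C)(C)C)CC(OC)OC | intermediate
15 | (6R)-3-hydroxy-8,8-dimethoxy-2,6-dimethyl-6-[(trimethylsilyl)oxy]oct-1-en-5-one, C3 epimers | C=C(C)C(O)CC(=O)[C@](C)(O[Si](C)(C)C)CC(OC)OC | intermediate
16 | (6R)-8,8-dimethoxy-2,6-dimethyl-6-[(trimethylsilyl)oxy]oct-1-ene-3,5-dione | C=C(C)C(=O)CC(=O)[C@](C)(O[Si](C)(C)C)CC(OC)OC | intermediate
17 | (6R)-6-hydroxy-8,8-dimethoxy-2,6-dimethyloct-1-ene-3,5-dione (not isolated) | C=C(C)C(=O)CC(=O)[C@](C)(O)CC(OC)OC | intermediate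
18 | (2R)-2-(2,2-dimethoxyethyl)-2-methyl-5-(prop-1-en-2-yl)furan-3(2H)-one | C=C(C)C1=CC(=O)[C@@](C)(CC(OC)OC)O1 | intermediate
19 | [(2R)-2-methyl-3-oxo-5-(prop-1-en-2-yl)-2,3-dihydrofuran-2-yl]acetaldehyde | C=C(C)C1=CC(=O)[C@@](C)(CC=O)O1 | intermediate
20 | tert-butyldimethyl(prop-2-yn-1-yloxy)silane | C#CCO[Si](C)(C)C(C)(C)C | starting material
21 | acrolein | C=CC=O | starting material
22 | lithium acetylide of 20 (not isolated) | [Li]C#CCO[Si](C)(C)C(C)(C)C | intermediate
23 | rac-6-[(tert-butyldimethylsilyl)oxy]hex-1-en-4-yn-3-ol | C=CC(O)C#CCO[Si](C)(C)C(C)(C)C | intermediate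
24 | (3R)-6-[(tert-butyldimethylsilyl)oxy]hex-1-en-4-yn-3-yl acetate | C=C[C@@H](OC(C)=O)C#CCO[Si](C)(C)C(C)(C)C | intermediate
25 | (3R)-6-[(tert-butyldimethylsilyl)oxy]hex-1-en-4-yn-3-ol | C=C[C@@H](O)C#CCO[Si](C)(C)C(C)(C)C | intermediate
26 | sodium cyclic alkenylaluminate of 25, 2,5-dihydro-1,2-oxaalumole (not isolated) | [Na+].C=C[C@@H]1C=C(CO[Si](C)(C)C(C)(C)C)[Al-](OCCOC)(OCCOC)O1 | intermediate
27 | (3R,4Z)-6-[(tert-butyldimethylsilyl)oxy]-5-iodohexa-1,4-dien-3-ol | C=C[C@@H](O)/C=C(\I)CO[Si](C)(C)C(C)(C)C | intermediate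
28 | (5R)-3-{[(tert-butyldimethylsilyl)oxy]methyl}-5-vinylfuran-2(5H)-one | C=C[C@@H]1C=C(CO[Si](C)(C)C(C)(C)C)C(=O)O1 | intermediate
29 | (5R)-3-(hydroxymethyl)-5-vinylfuran-2(5H)-one | C=C[C@@H]1C=C(CO)C(=O)O1 | intermediate
30 | (5R)-3-(bromomethyl)-5-vinylfuran-2(5H)-one | C=C[C@@H]1C=C(CBr)C(=O)O1 | intermediate
31 | allylzinc bromide from 30 (not isolated) | C=C[C@@H]1C=C(C[Zn]Br)C(=O)O1 | intermediate
32 | (4R,5R)-4-{(1S)-1-hydroxy-2-[(2R)-2-methyl-3-oxo-5-(prop-1-en-2-yl)-2,3-dihydrofuran-2-yl]ethyl}-3-methylidene-5-vinyloxolan-2-one (6R,7R,8S,10R) | C=C1C(=O)O[C@H](C=C)[C@H]1[C@@H](O)C[C@@]2(C)OC(C(C)=C)=CC2=O | intermediate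
33 | angelic acid, (2Z)-2-methylbut-2-enoic acid | C/C=C(/C)C(=O)O | starting material
34 | (1R)-1-[(2R,3R)-4-methylidene-5-oxo-2-vinyloxolan-3-yl]-2-[(2R)-2-methyl-3-oxo-5-(prop-1-en-2-yl)-2,3-dihydrofuran-2-yl]ethyl (2Z)-2-methylbut-2-enoate (6R,7R,8R,10R) | C=C1C(=O)O[C@H](C=C)[C@H]1[C@H](OC(=O)/C(C)=C\C)C[C@@]2(C)OC(C(C)=C)=CC2=O | intermediate
35 | 15-deoxybudlein A | C=C1C(=O)O[C@@H]2/C=C(/C)C3=CC(=O)[C@@](C)(C[C@@H](OC(=O)/C(C)=C\C)[C@@H]12)O3 | target

## Step count and risks

Total step count: 20. Longest linear sequence: 13 steps (steps 1–10, then 18–20, from (S)-lactic acid); the butenolide branch (steps 11–17) is 7 steps.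

**Most likely to fail, 1: step 20 (ring-closing metathesis).** A strained ten-membered ring with a trisubstituted, furanone-conjugated alkene may oligomerise instead of closing. The fallback sets out from 32 and comes back at 35. The ring is closed one step earlier on the free 8S alcohol 32, whose different C8 configuration and small hydroxyl change the ring-closing conformation, using the same catalyst under high dilution. This gives the macrocyclic alcohol 8-epi-8-O-deangeloyl-15-deoxybudlein A F4. Mitsunobu esterification of F4 with angelic acid 33 (PPh3, DIAD, toluene) then inverts C8 on the ring and gives 35 directly.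

**Most likely to fail, 2: step 19 (Mitsunobu with angelic acid).** C8 is flanked by a branched ring carbon and a neopentyl-type CH2, and angelic acid is only moderately acidic, so elimination or no reaction may win. The fallback sets out from 32 and comes back at 34. Inversion is first carried out with the small, much more acidic chloroacetic acid (PPh3, DIAD, toluene) to give the inverted ester (1R)-1-[(2R,3R)-4-methylidene-5-oxo-2-vinyloxolan-3-yl]-2-[(2R)-2-methyl-3-oxo-5-(prop-1-en-2-yl)-2,3-dihydrofuran-2-yl]ethyl chloroacetate F2. Thiourea with NaHCO3 in EtOH/THF at 40 °C removes the chloroacetyl group and gives the 8R alcohol (4R,5R)-4-{(1R)-1-hydroxy-2-[(2R)-2-methyl-3-oxo-5-(prop-1-en-2-yl)-2,3-dihydrofuran-2-yl]ethyl}-3-methylidene-5-vinyloxolan-2-one F3. F3 is then acylated with retention, the new bond being made at the acyl carbon, using the mixed anhydride of 33 and 2,4,6-trichlorobenzoyl chloride (Et3N; toluene, 80 °C, no DMAP, which keeps the Z geometry), to give 34.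

**Most likely to fail, 3: step 18 (Barbier coupling).** Aldehyde 19 can lose the furanone oxygen by β-elimination, the allylzinc can fragment, and the zinc alkoxide can migrate the lactone to O8. The fallback sets out from 30 and comes back at 32. Bromide 30 is borylated without base (B2pin2, Pd2(dba)3, THF, 60 °C) to the isolable allylboronate (5R)-3-[(4,4,5,5-tetramethyl-1,3,2-dioxaborolan-2-yl)methyl]-5-vinylfuran-2(5H)-one F1. F1 is heated with aldehyde 19 in toluene (40–60 °C, Sc(OTf)3 as optional catalyst); this allylboration runs through the same closed chair arrangement, anti to the vinyl group, and gives 32 after aqueous work-up, with no reducing metal, water or alkoxide near the aldehyde.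

## Further compounds

F1 | step 18 | (5R)-3-[(4,4,5,5-tetramethyl-1,3,2-dioxaborolan-2-yl)methyl]-5-vinylfuran-2(5H)-one | C=C[C@@H]1C=C(CB2OC(C)(C)C(C)(C)O2)C(=O)O1
F2 | step 19 | (1R)-1-[(2R,3R)-4-methylidene-5-oxo-2-vinyloxolan-3-yl]-2-[(2R)-2-methyl-3-oxo-5-(prop-1-en-2-yl)-2,3-dihydrofuran-2-yl]ethyl chloroacetate | C=C1C(=O)O[C@H](C=C)[C@H]1[C@H](OC(=O)CCl)C[C@@]2(C)OC(C(C)=C)=CC2=O
F3 | step 19 | (4R,5R)-4-{(1R)-1-hydroxy-2-[(2R)-2-methyl-3-oxo-5-(prop-1-en-2-yl)-2,3-dihydrofuran-2-yl]ethyl}-3-methylidene-5-vinyloxolan-2-one | C=C1C(=O)O[C@H](C=C)[C@H]1[C@H](O)C[C@@]2(C)OC(C(C)=C)=CC2=O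
F4 | step 20 | 8-epi-8-O-deangeloyl-15-deoxybudlein A, macrocyclic 8S alcohol | C=C1C(=O)O[C@@H]2/C=C(/C)C3=CC(=O)[C@@](C)(C[C@H](O)[C@@H]12)O3
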